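**Retrosynthetic overview**

1. Manuifolin D (13) ⇐ 4'-O-prenylation and carbonate removal of phenol 11 ⇐ aromatic Claisen shift of the 4'-O-prenyl ether 10, which puts the 1,1-dimethylallyl group on C-5'.
2. Isoflavan 10 ⇐ 2-cinnamylphenol 8 in one pot with a chiral aryl-λ3-iodane: oxa-cyclisation (ring C) and 2→3 shift of ring B, the laboratory copy of flavanone → 2-hydroxyisoflavanone, run at the flavan oxidation level so that C-3 (R) survives; a silane then removes the C-2 oxygen.
3. 8 ⇐ chalcone 5 by ethyl chloroformate/NaBH4 (quinone-methide deoxygenation; the same reagent protects 7-O and 2'-O) ⇐ acetophenone 4 + aldehyde 3 ⇐ 2,4-dihydroxybenzaldehyde 1 + prenyl bromide 2.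
4. Rings A and B are bought; ring C is the only ring formed (step 4).

Assumption: the stereocentre in the SMILES is read as (3R); the chiral iodane of step 4 is a reagent made separately in two known operations (Mitsunobu etherification of 2-iodoresorcinol with methyl (S)-lactate, then NaBO3·4H2O/AcOH) and is not counted as a route step.

**Route**

Step 1
Reactants: 1 2,4-dihydroxybenzaldehyde; 2 prenyl bromide (1-bromo-3-methylbut-2-ene)
Product: 3 2-hydroxy-4-[(3-methylbut-2-en-1-yl)oxy]benzaldehyde
Conditions: CsHCO3 (1.2 equiv), 2 (1.1 equiv), MeCN, 60 °C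
Reagents that add atoms: prenyl bromide 2, CC(C)=CCBr
Why: Williamson etherification; the 4-OH is the more acidic, non-chelated phenol (the 2-OH is hydrogen-bonded to the aldehyde), so a bicarbonate base alkylates it selectively.

Step 2
Reactants: 3 2-hydroxy-4-[(3-methylbut-2-en-1-yl)oxy]benzaldehyde; 4 1-(2,4-dihydroxyphenyl)ethanone
Product: 5 (E)-1-(2,4-dihydroxyphenyl)-3-{2-hydroxy-4-[(3-methylbut-2-en-1-yl)oxy]phenyl}prop-2-en-1-one (chalcone)
Conditions: LiN(SiMe3)2 (5.5 equiv), THF, −78 °C → rt; then 1 M HCl to pH 5, 0 °C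
Reagents that add atoms: none
Why: Claisen–Schmidt condensation (aldol addition, E1cB dehydration) run on the lithium polyanions so that no phenol protection is needed; the E-enone is the thermodynamic product.

Step 3
Reactants: 5 chalcone
Product: 8 ethyl 4-[(2E)-3-{2-[(ethoxycarbonyl)oxy]-4-[(3-methylbut-2-en-1-yl)oxy]phenyl}prop-2-en-1-yl]-3-hydroxyphenyl carbonate (2-cinnamylphenol), via tris(ethyl carbonate) chalcone 6 (not isolated), via ortho-quinone methide 7 (not isolated)
Conditions: ClCO2Et (3.5 equiv), Et3N (4 equiv), THF, 0 °C; filter; then NaBH4 (6 equiv), THF/H2O, 0 °C → rt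
Reagents that add atoms: ethyl chloroformate, CCOC(=O)Cl
Why: reductive deoxygenation of an ortho-acyloxyaryl ketone through an ortho-quinone methide: hydride reduces the ketone 1,2, the 2'-carbonate migrates to the new alkoxide and is expelled by the phenoxide to give 7, and a second hydride adds at the quinone-methide carbon, which keeps the E-alkene, frees only the ring A ortho-phenol and leaves the other two carbonates as protecting groups.

Step 4
Reactants: 8 2-cinnamylphenol
Product: 10 ethyl (3R)-3-{2-[(ethoxycarbonyl)oxy]-4-[(3-methylbut-2-en-1-yl)oxy]phenyl}-3,4-dihydro-2H-chromen-7-yl carbonate, via 2-methoxyisoflavan 9 (not isolated)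
Conditions: (R,R)-Ar*I(OAc)2 (1.1 equiv; Ar* = 2,6-bis{[(2R)-1-methoxy-1-oxopropan-2-yl]oxy}phenyl), BF3·OEt2 (2 equiv), MeOH (4 equiv), CH2Cl2, −78 °C; then Et3SiH (6 equiv), −78 → −30 °C
Reagents that add atoms: none
Why: Proposed new method: the BF3-activated chiral aryl-λ3-iodane (trivalent iodine) attacks the electron-rich styrene at the CH2-bearing carbon (the Re face there leads to 3R), the ring A phenol closes ring C by 6-endo attack at the benzylic carbon, and the para-alkoxy-activated ring B, anti-periplanar to the C–I bond in the 2,3-trans adduct, shifts from C-2 to C-3 with inversion as the iodoarene leaves, so C-3 is set by reagent-controlled face selection and the O-1-stabilised oxocarbenium ion is trapped by MeOH as 9 and then reduced by Et3SiH/BF3 to the C-2 methylene of 10; this is the flavanone → 2-hydroxyisoflavanone aryl shift run at the flavan oxidation level, and the closest known reactions are the enantioselective oxidative 1,2-aryl migration of chalcones and aryl alkenes to α-aryl acetals with lactate-based iodanes, the iodane-mediated cyclisation of 4-arylbut-3-enoic acids with aryl migration, the 2→3 aryl shift in solvolysis of 2,3-trans-flavan-3-yl sulfonates, and Et3SiH/BF3 reduction of 2-alkoxychromans; I commit to the (R,R)-reagent, but which antipode delivers iodine to the needed face cannot be derived with certainty and must be confirmed on the first run ((S,S)-reagent if reversed).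

Step 5
Reactants: 10 (3R)-isoflavan bis(ethyl carbonate) 4'-prenyl ether
Product: 11 ethyl (3R)-3-[2-[(ethoxycarbonyl)oxy]-4-hydroxy-5-(2-methylbut-3-en-2-yl)phenyl]-3,4-dihydro-2H-chromen-7-yl carbonate
Conditions: PhNEt2, 190 °C (sealed tube), 2 h
Reagents that add atoms: none
Why: aromatic Claisen rearrangement ([3,3]-sigmatropic) of the aryl prenyl ether delivers the 1,1-dimethylallyl group with allyl inversion; C-5' (para to the 2'-oxygen, one ortho neighbour) is favoured over the doubly flanked C-3', and the remote C-3 stereocentre is not touched.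

Step 6
Reactants: 11 phenol; 2 prenyl bromide
Product: 13 manuifolin D, via manuifolin D bis(ethyl carbonate) 12 (not isolated)
Conditions: K2CO3 (2 equiv), 2 (1.3 equiv), DMF, rt; then pyrrolidine (10 equiv), rt
Reagents that add atoms: prenyl bromide 2, CC(C)=CCBr
Why: Williamson etherification of the only free phenol, then aminolysis of both aryl carbonates by pyrrolidine (which also destroys excess bromide before the phenols are uncovered); no acid is used, so the prenyl ether and the 1,1-dimethylallyl group survive.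

**Compound list**

1 | 2,4-dihydroxybenzaldehyde | O=Cc1ccc(O)cc1O | starting material
2 | prenyl bromide (1-bromo-3-methylbut-2-ene) | CC(C)=CCBr | starting material
3 | 2-hydroxy-4-[(3-methylbut-2-en-1-yl)oxy]benzaldehyde | CC(C)=CCOc1ccc(C=O)c(O)c1 | intermediate
4 | 1-(2,4-dihydroxyphenyl)ethanone | CC(=O)c1ccc(O)cc1O | starting material
5 | (E)-1-(2,4-dihydroxyphenyl)-3-{2-hydroxy-4-[(3-methylbut-2-en-1-yl)oxy]phenyl}prop-2-en-1-one | CC(C)=CCOc1ccc(/C=C/C(=O)c2ccc(O)cc2O)c(O)c1 | intermediate
6 | tris(ethyl carbonate) of chalcone 5 | CCOC(=O)Oc1ccc(C(=O)/C=C/c2ccc(OCC=C(C)C)cc2OC(=O)OCC)c(OC(=O)OCC)c1 | intermediate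
7 | ortho-quinone methide (6-[(2E)-3-arylprop-2-en-1-ylidene]-3-(ethoxycarbonyloxy)cyclohexa-2,4-dien-1-one; exocyclic geometry not defined) | CCOC(=O)OC1=CC(=O)C(=C/C=C/c2ccc(OCC=C(C)C)cc2OC(=O)OCC)C=C1 | intermediate
8 | ethyl 4-[(2E)-3-{2-[(ethoxycarbonyl)oxy]-4-[(3-methylbut-2-en-1-yl)oxy]phenyl}prop-2-en-1-yl]-3-hydroxyphenyl carbonate | CCOC(=O)Oc1ccc(C/C=C/c2ccc(OCC=C(C)C)cc2OC(=O)OCC)c(O)c1 | intermediate
9 | (3R)-2-methoxyisoflavan 7,2'-bis(ethyl carbonate) 4'-prenyl ether (mixture of C-2 epimers) | CCOC(=O)Oc1cc(OCC=C(C)C)ccc1[C@@H]1C(OC)Oc2cc(OC(=O)OCC)ccc2C1 | intermediate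
10 | ethyl (3R)-3-{2-[(ethoxycarbonyl)oxy]-4-[(3-methylbut-2-en-1-yl)oxy]phenyl}-3,4-dihydro-2H-chromen-7-yl carbonate | CCOC(=O)Oc1cc(OCC=C(C)C)ccc1[C@@H]1COc2cc(OC(=O)OCC)ccc2C1 | intermediate
11 | ethyl (3R)-3-[2-[(ethoxycarbonyl)oxy]-4-hydroxy-5-(2-methylbut-3-en-2-yl)phenyl]-3,4-dihydro-2H-chromen-7-yl carbonate | CCOC(=O)Oc1cc(O)c(C(C)(C)C=C)cc1[C@@H]1COc2cc(OC(=O)OCC)ccc2C1 | intermediate
12 | manuifolin D 7,2'-bis(ethyl carbonate) | CCOC(=O)Oc1cc(OCC=C(C)C)c(C(C)(C)C=C)cc1[C@@H]1COc2cc(OC(=O)OCC)ccc2C1 | intermediate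
13 | manuifolin D, (3R)-7,2'-dihydroxy-4'-[(3-methylbut-2-en-1-yl)oxy]-5'-(2-methylbut-3-en-2-yl)isoflavan | C=CC(C)(C)c1cc([C@@H]2COc3cc(O)ccc3C2)c(O)cc1OCC=C(C)C | target

**Count and risks**

Total step count: 6. Longest linear sequence: 6 (1 → 3 → 5 → 8 → 10 → 11 → 13).

Step 4 is the most likely to fail. The hazards are oxidation of the free phenol or attack on the prenyl alkene by the iodane, elimination instead of aryl shift, imperfect face selectivity, and loss of the prenyl ether under BF3. If only the prenyl group is lost, the sole free phenol can be re-prenylated. The fallback is a stepwise, stereospecific version of the same aryl shift that takes C-3 from an epoxide instead of from the iodane. It sets out from 6 (isolated after the acylation half of step 3) and comes back at 10 without passing through 8.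
- Nucleophilic asymmetric epoxidation of the enone of 6 with N-(9-anthracenylmethyl)-O-benzylcinchonidinium bromide (10 mol %), aqueous NaOCl, toluene, −20 °C gives the (2S,3R)-epoxy ketone F1. This is the pseudo-enantiomer that gives (2S,3R)-epoxides of chalcones, and a nucleophilic oxidant leaves the electron-rich alkenes alone.
- NaBH4 (THF/H2O, 0 °C, quenched at pH 7) repeats the carbonate-transfer reduction of step 3 through the epoxy ortho-quinone methide F2 to the (2R,3R)-epoxy phenol F3.
- Catalytic camphorsulfonic acid (CH2Cl2, 0 °C) closes ring C by 6-endo opening at the benzylic carbon with inversion, giving the (2S,3R)-2,3-trans-flavan-3-ol F4.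
- Tf2O and 2,6-di-tert-butyl-4-methylpyridine (CH2Cl2, −78 °C) give the triflate F5, which ionises with participation of the anti-periplanar ring B (2→3 shift, inversion at C-3). Et3SiH added to the same flask reduces the oxocarbenium ion to 10.

Step 5 is the second risk. The hazards are rearrangement to C-3', cyclisation of the ortho-(1,1-dimethylallyl)phenol to a dihydrobenzofuran on prolonged heating, and thermal loss of carbonate. The fallback replaces the sigmatropic shift by a cross-coupling; it sets out from 10 and comes back at 11.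
- The prenyl ether of 10 is cleaved with CeCl3·7H2O/NaI (MeCN, 60 °C) to the phenol F6.
- N-iodosuccinimide with catalytic TsOH (MeCN, −20 °C) iodinates F6 ortho to the free hydroxyl at the open C-5' position, giving the iodophenol F7. Ring A is deactivated by its carbonate.
- F7 is coupled with 3-methylbut-2-enylboronic acid pinacol ester under γ-selective Suzuki–Miyaura conditions: Pd(OAc)2, 2-{bis[3,5-bis(trifluoromethyl)phenyl]phosphino}-3,6-dimethoxy-2',4',6'-triisopropylbiphenyl, CsF, THF, 50 °C. Fast reductive elimination from the γ-bound allyl gives the branched product 11. The ligand is named from memory and the choice should be checked in a short screen.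

Step 2 is the third risk. The aldehyde is deprotonated to a poorly electrophilic phenoxide and the ketone must react as a trianion, so conversion may be low. The fallback is a Wittig olefination under near-neutral conditions, where the aldehyde stays a neutral, chelated phenol; it sets out from 3 and comes back at 5.
- Commercial 2-chloro-1-(2,4-dihydroxyphenyl)ethanone and PPh3 (toluene, 80 °C) give the phosphonium chloride F8.
- Aqueous NaHCO3 liberates the stabilised ylide F9, which is heated with 3 (toluene, 100 °C) to give the (E)-chalcone 5.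

Further compounds

F1 | step 4 | (2S,3R)-epoxy ketone, tris(ethyl carbonate) | CCOC(=O)Oc1ccc(C(=O)[C@H]2O[C@@H]2c3ccc(OCC=C(C)C)cc3OC(=O)OCC)c(OC(=O)OCC)c1
F2 | step 4 | epoxy ortho-quinone methide (epoxide configuration as in F3) | CCOC(=O)OC1=CC(=O)C(=C[C@H]2O[C@@H]2c3ccc(OCC=C(C)C)cc3OC(=O)OCC)C=C1
F3 | step 4 | ethyl 4-{[(2R,3R)-3-{2-[(ethoxycarbonyl)oxy]-4-[(3-methylbut-2-en-1-yl)oxy]phenyl}oxiran-2-yl]methyl}-3-hydroxyphenyl carbonate | CCOC(=O)Oc1ccc(C[C@H]2O[C@@H]2c3ccc(OCC=C(C)C)cc3OC(=O)OCC)c(O)c1
F4 | step 4 | ethyl (2S,3R)-2-{2-[(ethoxycarbonyl)oxy]-4-[(3-methylbut-2-en-1-yl)oxy]phenyl}-3-hydroxy-3,4-dihydro-2H-chromen-7-yl carbonate | CCOC(=O)Oc1ccc2c(c1)O[C@@H](c3ccc(OCC=C(C)C)cc3OC(=O)OCC)[C@H](O)C2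
F5 | step 4 | 3-O-triflate of F4 | CCOC(=O)Oc1ccc2c(c1)O[C@@H](c3ccc(OCC=C(C)C)cc3OC(=O)OCC)[C@H](OS(=O)(=O)C(F)(F)F)C2
F6 | step 5 | ethyl (3R)-3-{2-[(ethoxycarbonyl)oxy]-4-hydroxyphenyl}-3,4-dihydro-2H-chromen-7-yl carbonate | CCOC(=O)Oc1cc(O)ccc1[C@@H]1COc2cc(OC(=O)OCC)ccc2C1
F7 | step 5 | ethyl (3R)-3-{2-[(ethoxycarbonyl)oxy]-4-hydroxy-5-iodophenyl}-3,4-dihydro-2H-chromen-7-yl carbonate | CCOC(=O)Oc1cc(O)c(I)cc1[C@@H]1COc2cc(OC(=O)OCC)ccc2C1
F8 | step 2 | [2-(2,4-dihydroxyphenyl)-2-oxoethyl]triphenylphosphonium chloride | O=C(C[P+](c1ccccc1)(c1ccccc1)c1ccccc1)c1ccc(O)cc1O.[Cl-]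
F9 | step 2 | 1-(2,4-dihydroxyphenyl)-2-(triphenyl-λ5-phosphanylidene)ethanone | O=C(C=P(c1ccccc1)(c1ccccc1)c1ccccc1)c1ccc(O)cc1O
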